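**Plan**

- Retrosynthesis: ring C is opened at O1–C2, giving the 2'-hydroxychalcone and then its carbinol. Ring A is cut at C5–C6, C4a–C8a and C8–C8a into a chromium methoxy(1-methoxyvinyl)carbene, one CO ligand and a terminal alkyne. The alkyne is cut at C4–C4a (acetylide addition) and C2–C3 (Wittig) back to 2,3,4-trimethoxybenzaldehyde.
- Forward: the ring B aldehyde is extended to the chain ArCH=CH–CH(OTBS)–C≡CH, ring A is built onto the alkyne by benzannulation, and ring C is closed last by iodine–DMSO cyclisation.
- Enabling feature: in ring A the C8a oxygen is para to the C6 methoxyl, the C7 methoxyl sits beside it, and the acyl carbon C4 sits on C4a ortho to that oxygen. This is the 4-alkoxyphenol pattern of a carbene/alkyne/CO benzannulation (carbene carbon to C6, vinyl carbons to C7 and C8, CO to C8a, alkyne to C5 and C4a).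
- Stereochemistry: the target has no stereocentre. The E-olefin comes from the Wittig step, and the racemic carbinol centre is oxidised away.

Key step: step 5

Assumption: carbinol-bearing intermediates are carried as racemates and the two Cr(CO)3 complexes passed through in the key step as diastereomer mixtures; in their SMILES the η6-bound Cr(CO)3 unit is written as a dot-joined fragment.

**Route**

Step 1
Reactants: 1 2,3,4-trimethoxybenzaldehyde; 2 (triphenylphosphoranylidene)acetaldehyde
Product: 3 (E)-3-(2,3,4-trimethoxyphenyl)prop-2-enal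
Conditions: PhMe, 90 °C
Reagents that add atoms: none
Why: Wittig olefination with the stabilised formylmethylene ylide homologates the aryl aldehyde by two carbons and should give the E-enal under thermodynamic control.

Step 2
Reactants: 3 (E)-3-(2,3,4-trimethoxyphenyl)prop-2-enal; 4 ethynylmagnesium bromide (HC≡CMgBr)
Product: 5 (E)-1-(2,3,4-trimethoxyphenyl)pent-1-en-4-yn-3-ol (racemic)
Conditions: THF, −78 to 0 °C; then aq NH4Cl
Reagents that add atoms: none
Why: Grignard 1,2-addition of the acetylide to the enal carbonyl outruns conjugate addition and should give the racemic allylic propargylic alcohol, whose stereocentre is erased later by oxidation.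

Step 3
Reactants: 5 (E)-1-(2,3,4-trimethoxyphenyl)pent-1-en-4-yn-3-ol
Product: 6 (E)-tert-butyldimethyl{[1-(2,3,4-trimethoxyphenyl)pent-1-en-4-yn-3-yl]oxy}silane (racemic)
Conditions: TBSCl, imidazole, DMF, rt
Reagents that add atoms: tert-butyldimethylsilyl chloride, CC(C)(C)[Si](C)(C)Cl
Why: Silyl ether protection with TBSCl and imidazole is base-mediated, so the acid-labile doubly activated carbinol survives, and it keeps the alkyne electron-neutral where the corresponding ynone would be too electron-poor for the benzannulation.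

Step 4
Reactants: 7 methyl vinyl ether; 8 hexacarbonylchromium Cr(CO)6 (zerovalent chromium)
Product: 11 pentacarbonyl[methoxy(1-methoxyethenyl)carbene]chromium (CO)5Cr=C(OMe)C(OMe)=CH2, via 1-methoxyvinyllithium 9 (not isolated), via lithium acylpentacarbonylchromate 10 (not isolated)
Conditions: 7 (excess), t-BuLi, THF, −78 to 0 °C; Cr(CO)6, THF, −78 °C to rt; solvent switch, Me3OBF4, CH2Cl2, 0 °C
Reagents that add atoms: trimethyloxonium tetrafluoroborate, C[O+](C)C.F[B-](F)(F)F
Why: Fischer carbene synthesis, in which alpha-lithiation of the enol ether gives 1-methoxyvinyllithium, this adds to a CO ligand of Cr(CO)6, and the hard Meerwein salt O-methylates the acylchromate under anhydrous conditions that spare the enol ether.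

Step 5
Reactants: 6 (E)-tert-butyldimethyl{[1-(2,3,4-trimethoxyphenyl)pent-1-en-4-yn-3-yl]oxy}silane; 11 pentacarbonyl[methoxy(1-methoxyethenyl)carbene]chromium
Product: 14 tert-butyl{2-[(E)-1-(tert-butyldimethylsilyloxy)-3-(2,3,4-trimethoxyphenyl)prop-2-en-1-yl]-4,5-dimethoxyphenoxy}dimethylsilane, via phenol tricarbonylchromium complex 12 (not isolated), via silyl ether tricarbonylchromium complex 13 (not isolated)
Conditions: TBSCl, i-Pr2NEt, CH2Cl2 (degassed, 0.1 M), 55 °C, sealed tube; then air, MeCN, rt
Reagents that add atoms: tert-butyldimethylsilyl chloride, CC(C)(C)[Si](C)(C)Cl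
Why: Dötz benzannulation: loss of one CO from 11 lets the terminal alkyne insert into Cr=C so that its CH carbon bonds to the carbene carbon (C5–C6), and CO insertion at the new carbene centre forms C4a–C8a and a chromium-bound dienylketene. Ring A then closes by 6π-electrocyclisation between the ketene carbon and the CH2 terminus of the methoxyvinyl unit (C8–C8a), and the cyclohexadienone tautomerises to the Cr(CO)3-bound phenol 12. The closest known reactions are benzannulations of alpha-substituted alkenyl(methoxy)carbene complexes of zerovalent chromium, including cyclic alpha-alkoxyalkenyl ones, with terminal propargylic ethers under in situ silylation. No lasting stereocentre is made, since the carbinol centre stays racemic and the planar chirality of 12 and 13 disappears on decomplexation. The side chain must end up ortho to the new oxygen, which the steric preference of a terminal alkyne to place its substituted carbon next to the inserting CO secures, while the alkenyl (not aryl) carbene favours the phenol over five-ring products. TBSCl and i-Pr2NEt cap the acidic complexed phenol as it forms, which blocks loss of the benzylic silyloxy group to an ortho-quinone methide and its 6π closure onto the styryl unit, and air in MeCN then removes Cr(CO)3 without oxidising the fully etherified ring.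

Step 6
Reactants: 14 tert-butyl{2-[(E)-1-(tert-butyldimethylsilyloxy)-3-(2,3,4-trimethoxyphenyl)prop-2-en-1-yl]-4,5-dimethoxyphenoxy}dimethylsilane
Product: 15 2-[(E)-1-hydroxy-3-(2,3,4-trimethoxyphenyl)prop-2-en-1-yl]-4,5-dimethoxyphenol (racemic)
Conditions: Bu4NF, THF, 0 °C; then pH 7 phosphate buffer
Reagents that add atoms: none
Why: Fluoride-induced desilylation cleaves the aryl and the alkyl silyl ether under basic, non-ionising conditions, and the neutral work-up should keep the doubly activated carbinol from ionising before it is oxidised.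

Step 7
Reactants: 15 2-[(E)-1-hydroxy-3-(2,3,4-trimethoxyphenyl)prop-2-en-1-yl]-4,5-dimethoxyphenol
Product: 16 (E)-1-(2-hydroxy-4,5-dimethoxyphenyl)-3-(2,3,4-trimethoxyphenyl)prop-2-en-1-one
Conditions: activated MnO2, CH2Cl2, rt
Reagents that add atoms: none
Why: MnO2 oxidation is selective for the allylic and benzylic carbinol, and the ketone formed is stabilised by its hydrogen bond to the ortho phenol, so the 2'-hydroxychalcone should result.

Step 8
Reactants: 16 (E)-1-(2-hydroxy-4,5-dimethoxyphenyl)-3-(2,3,4-trimethoxyphenyl)prop-2-en-1-one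
Product: 18 6,7-dimethoxy-2-(2,3,4-trimethoxyphenyl)-4H-chromen-4-one, via flavanone 17 (not isolated)
Conditions: I2 (10 mol %), DMSO, 130 °C
Reagents that add atoms: none
Why: Iodine–DMSO oxidative cyclisation of a 2'-hydroxychalcone, in which 6-endo oxa-Michael closure forms ring C as the flavanone and iodine dehydrogenates it across C2–C3 while DMSO reoxidises the HI formed.

**Compound list**

1 | 2,3,4-trimethoxybenzaldehyde | COc1ccc(C=O)c(OC)c1OC | starting material
2 | (triphenylphosphoranylidene)acetaldehyde | O=CC=P(c1ccccc1)(c1ccccc1)c1ccccc1 | starting material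
3 | (E)-3-(2,3,4-trimethoxyphenyl)prop-2-enal | COc1ccc(/C=C/C=O)c(OC)c1OC | intermediate
4 | ethynylmagnesium bromide | C#C[Mg]Br | starting material
5 | (E)-1-(2,3,4-trimethoxyphenyl)pent-1-en-4-yn-3-ol (racemic) | C#CC(O)/C=C/c1ccc(OC)c(OC)c1OC | intermediate
6 | (E)-tert-butyldimethyl{[1-(2,3,4-trimethoxyphenyl)pent-1-en-4-yn-3-yl]oxy}silane (racemic) | C#CC(O[Si](C)(C)C(C)(C)C)/C=C/c1ccc(OC)c(OC)c1OC | intermediate
7 | methyl vinyl ether | COC=C | starting material
8 | hexacarbonylchromium Cr(CO)6 | O=C=[Cr](=C=O)(=C=O)(=C=O)(=C=O)=C=O | starting material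
9 | 1-methoxyvinyllithium (not isolated) | [Li]C(=C)OC | intermediate
10 | lithium pentacarbonyl(2-methoxyprop-2-enoyl)chromate (not isolated) | [Li+].[O-]C(C(=C)OC)=[Cr](=C=O)(=C=O)(=C=O)(=C=O)=C=O | intermediate
11 | pentacarbonyl[methoxy(1-methoxyethenyl)carbene]chromium | COC(=C)C(OC)=[Cr](=C=O)(=C=O)(=C=O)(=C=O)=C=O | intermediate
12 | tricarbonyl{η6-2-[(E)-1-(tert-butyldimethylsilyloxy)-3-(2,3,4-trimethoxyphenyl)prop-2-en-1-yl]-4,5-dimethoxyphenol}chromium, Cr(CO)3 on ring A (not isolated) | COc1cc(O)c(cc1OC)C(O[Si](C)(C)C(C)(C)C)/C=C/c1ccc(OC)c(OC)c1OC.O=C=[Cr](=C=O)=C=O | intermediate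
13 | tricarbonyl(η6-arene)chromium complex of 14, Cr(CO)3 on ring A (not isolated) | COc1cc(O[Si](C)(C)C(C)(C)C)c(cc1OC)C(O[Si](C)(C)C(C)(C)C)/C=C/c1ccc(OC)c(OC)c1OC.O=C=[Cr](=C=O)=C=O | intermediate
14 | tert-butyl{2-[(E)-1-(tert-butyldimethylsilyloxy)-3-(2,3,4-trimethoxyphenyl)prop-2-en-1-yl]-4,5-dimethoxyphenoxy}dimethylsilane (racemic) | COc1cc(O[Si](C)(C)C(C)(C)C)c(cc1OC)C(O[Si](C)(C)C(C)(C)C)/C=C/c1ccc(OC)c(OC)c1OC | intermediate
15 | 2-[(E)-1-hydroxy-3-(2,3,4-trimethoxyphenyl)prop-2-en-1-yl]-4,5-dimethoxyphenol (racemic) | COc1cc(O)c(cc1OC)C(O)/C=C/c1ccc(OC)c(OC)c1OC | intermediate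
16 | (E)-1-(2-hydroxy-4,5-dimethoxyphenyl)-3-(2,3,4-trimethoxyphenyl)prop-2-en-1-one | COc1cc(O)c(cc1OC)C(=O)/C=C/c1ccc(OC)c(OC)c1OC | intermediate
17 | 6,7-dimethoxy-2-(2,3,4-trimethoxyphenyl)chroman-4-one (racemic, not isolated) | COc1cc2OC(CC(=O)c2cc1OC)c1ccc(OC)c(OC)c1OC | intermediate
18 | 6,7-dimethoxy-2-(2,3,4-trimethoxyphenyl)-4H-chromen-4-one | COc1cc2oc(-c3ccc(OC)c(OC)c3OC)cc(=O)c2cc1OC | target

**Step count and risks**

Total step count: 8. Longest linear sequence: 7 steps (steps 1, 2, 3, 5, 6, 7, 8 from 2,3,4-trimethoxybenzaldehyde); step 4 is a one-step branch that joins at step 5.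

Steps most likely to fail:

1. Step 5. The chromium vinylcarbene and ketene intermediates may be diverted into double alkyne insertion or five-ring channels. Alternatively, silylation may lag behind ring formation, so that the complexed phenol expels its benzylic silyloxy group and the resulting ortho-quinone methide closes onto the styryl double bond to a 2H-chromene. The fallback leaves the styryl unit out of the benzannulation and adds it afterwards by aldol condensation. It sets out from 11, which is combined under the same protocol (TBSCl, i-Pr2NEt, CH2Cl2, 55 °C; then air, MeCN) with commercial tert-butyldimethyl(but-3-yn-2-yloxy)silane (C#CC(C)O[Si](C)(C)C(C)(C)C). This should pass through tricarbonyl{η6-2-[1-(tert-butyldimethylsilyloxy)ethyl]-4,5-dimethoxyphenol}chromium F1 and tricarbonyl{η6-tert-butyl{2-[1-(tert-butyldimethylsilyloxy)ethyl]-4,5-dimethoxyphenoxy}dimethylsilane}chromium F2 to the free arene tert-butyl{2-[1-(tert-butyldimethylsilyloxy)ethyl]-4,5-dimethoxyphenoxy}dimethylsilane F3. Bu4NF in THF should then give 2-(1-hydroxyethyl)-4,5-dimethoxyphenol F4, and MnO2 in CH2Cl2 should give 1-(2-hydroxy-4,5-dimethoxyphenyl)ethan-1-one F5. Claisen–Schmidt condensation of this ketone with 1 (KOH, EtOH, rt) comes back to the route at 16.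

2. Step 6. Once both silyl groups are off, the ortho-hydroxybenzyl allylic carbinol may ionise during desilylation, work-up or on the MnO2 surface of step 7, and the ortho-quinone methide would electrocyclise to the flav-3-ene. The fallback never liberates the carbinol next to a free phenol. It sets out from 14, where DDQ in CH2Cl2/pH 7 buffer at 0 °C should oxidise the doubly activated benzylic allylic silyl ether directly to the enone (E)-1-[2-(tert-butyldimethylsilyloxy)-4,5-dimethoxyphenyl]-3-(2,3,4-trimethoxyphenyl)prop-2-en-1-one F6. Bu4NF buffered with AcOH (THF, 0 °C) then frees the phenol, and the sequence comes back at 16, bypassing step 7 as well.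

3. Step 4. The electron-rich carbene complex may be lost during O-methylation, either through slow alkylation of the lithium acylate with decomposition, or through hydrolysis of the enol ether by acid released from the oxonium salt. The fallback replaces alkylation by acylation and alcoholysis at the carbene carbon. It sets out from 10, which is exchanged with aqueous Me4NBr to the storable salt tetramethylammonium pentacarbonyl(2-methoxyprop-2-enoyl)chromate F7. Acetyl bromide in CH2Cl2 at −40 °C should convert this into pentacarbonyl[acetoxy(1-methoxyethenyl)carbene]chromium F8, and addition of MeOH at −40 °C to rt exchanges acetoxy for methoxy and comes back to the route at 11.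

**Further compounds**

F1 | step 5 | tricarbonyl{η6-2-[1-(tert-butyldimethylsilyloxy)ethyl]-4,5-dimethoxyphenol}chromium | COc1cc(O)c(cc1OC)C(C)O[Si](C)(C)C(C)(C)C.O=C=[Cr](=C=O)=C=O
F2 | step 5 | tricarbonyl{η6-tert-butyl{2-[1-(tert-butyldimethylsilyloxy)ethyl]-4,5-dimethoxyphenoxy}dimethylsilane}chromium | COc1cc(O[Si](C)(C)C(C)(C)C)c(cc1OC)C(C)O[Si](C)(C)C(C)(C)C.O=C=[Cr](=C=O)=C=O
F3 | step 5 | tert-butyl{2-[1-(tert-butyldimethylsilyloxy)ethyl]-4,5-dimethoxyphenoxy}dimethylsilane | COc1cc(O[Si](C)(C)C(C)(C)C)c(cc1OC)C(C)O[Si](C)(C)C(C)(C)C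
F4 | step 5 | 2-(1-hydroxyethyl)-4,5-dimethoxyphenol | COc1cc(O)c(cc1OC)C(C)O
F5 | step 5 | 1-(2-hydroxy-4,5-dimethoxyphenyl)ethan-1-one | COc1cc(O)c(cc1OC)C(C)=O
F6 | step 6 | (E)-1-[2-(tert-butyldimethylsilyloxy)-4,5-dimethoxyphenyl]-3-(2,3,4-trimethoxyphenyl)prop-2-en-1-one | COc1cc(O[Si](C)(C)C(C)(C)C)c(cc1OC)C(=O)/C=C/c1ccc(OC)c(OC)c1OC
F7 | step 4 | tetramethylammonium pentacarbonyl(2-methoxyprop-2-enoyl)chromate | C[N+](C)(C)C.[O-]C(C(=C)OC)=[Cr](=C=O)(=C=O)(=C=O)(=C=O)=C=O
F8 | step 4 | pentacarbonyl[acetoxy(1-methoxyethenyl)carbene]chromium | CC(=O)OC(C(=C)OC)=[Cr](=C=O)(=C=O)(=C=O)(=C=O)=C=O
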